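**Plan**

1. Retrosynthesis: the O9–tigloyl and O8–(R)-2-methylbutanoyl ester bonds are cut first. Ring B is then cut at C10–C1 and C4–C5, after C1 is given a carboxyl group tied to O9 as a γ-lactone and the C5 methyl (C14) is raised to a formyl group. Ring A goes back to p-benzoquinone mono(dimethyl ketal).
2. Enabling feature: in ring B, C1 is α to the C2 ketone, and C10 carries on its ring-A neighbour C9 an α-oxygen that is cis to the C10–C1 bond. A 3-oxohex-4-enoate ester on O9 (supplying C1–C4 and C15) is therefore a traceless tether, lost later as CO2. It delivers C1 to C10 of the C5(CHO)=C10 enal from the α face and leaves C5 placed to close onto C4.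
3. Forward order: ring A is built first (asymmetric Rh-catalysed isopropenyl addition, epoxidation, Wittig homologation with epoxide opening to a γ-hydroxy enal). After acylation of 9-OH, one double Michael cascade closes the lactone and then, last, ring B.
4. End game: CHO to CH3; C8 ketal to ketone to 8α-OH; esterification at O8; hydrolytic decarboxylation (frees 9-OH, C1 becomes CH2); tigloylation.
5. Stereochemistry: C7 from the chiral Rh catalyst; C9 from epoxidation anti to the isopropenyl group; C10, C5 and C4 from the tethered cascade; C8 from axial hydride addition anti to the axial C9–O bond; the acyl stereocentre from (R)-2-methylbutanoic acid; the E tiglate from tigloyl chloride.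

Key step: step 7

Remark: eremophilane numbering is used for the decalin compounds (ring B = C1–C5 and C10; ring A = C5–C10; isopropenyl = C11–C13; C14 on C5; C15 on C4). β is the face of the C5 substituent C14.
Assumption: (R)-2-methylbutanoic acid and tigloyl chloride are bought as such; the other starting materials are catalogue compounds.

**Step 1**
Reactants: 1 4,4-dimethoxycyclohexa-2,5-dien-1-one; 2 isopropenylboronic acid pinacol ester
Product: 3 (5R)-4,4-dimethoxy-5-(prop-1-en-2-yl)cyclohex-2-en-1-one
Conditions: [Rh(cod)OH]2 (2.5 mol %), (R)-BINAP (6 mol %), dioxane/H2O (10:1), 35 °C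
Reagents that add atoms: none
Why: Hayashi–Miyaura rhodium-catalysed asymmetric 1,4-addition desymmetrises the dienone, the BINAP–Rh–alkenyl species adding to one enantiotopic alkene face so that C7 should be set as R (the (R)-ligand is chosen by analogy with cyclohex-2-enone), and the base-free conditions should keep the adduct from losing methanol to a phenol.

**Step 2**
Reactants: 3 (5R)-enone
Product: 4 (1R,4R,6S)-5,5-dimethoxy-4-(prop-1-en-2-yl)-7-oxabicyclo[4.1.0]heptan-2-one
Conditions: 30% H2O2, NaOH (0.2 equiv), MeOH, 0 °C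
Reagents that add atoms: hydrogen peroxide, OO
Why: Weitz–Scheffer nucleophilic epoxidation touches only the enone, and hydroperoxide should add to the β-carbon anti to the isopropenyl group two carbons away (as in the epoxidation of carvone), which puts the oxirane oxygen, the future O9, on the α face.

**Step 3**
Reactants: 4 epoxy ketone
Product: 5 (1S,4R,6S)-5,5-dimethoxy-2-(methoxymethylidene)-4-(prop-1-en-2-yl)-7-oxabicyclo[4.1.0]heptane (E/Z mixture)
Conditions: MeOCH2PPh3Cl, KHMDS, THF, −78 to 0 °C
Reagents that add atoms: (methoxymethyl)triphenylphosphonium chloride, COC[P+](c1ccccc1)(c1ccccc1)c1ccccc1.[Cl-]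
Why: Wittig methoxymethylenation of the ketone with a non-stabilised ylide brings in the carbon that becomes C14; the oxirane should be inert to the ylide at low temperature and the enol ether geometry is of no consequence.

**Step 4**
Reactants: 5 epoxy enol ether
Product: 6 (3S,5R)-3-hydroxy-4,4-dimethoxy-5-(prop-1-en-2-yl)cyclohex-1-ene-1-carbaldehyde
Conditions: PPTS (cat.), THF/H2O (9:1), 0 °C to rt
Reagents that add atoms: water, O
Why: Acid-induced vinylogous (SN2'-type) opening of the vinyl oxirane by the enol ether and hydrolysis of the oxocarbenium ion should give the γ-hydroxy enal with the C9–O bond untouched (configuration retained), the α-oxygenated dimethyl ketal hydrolysing more slowly and C8 carrying no hydrogen that would allow dehydration.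

**Step 5**
Reactants: 7 Meldrum's acid; 8 (2E)-but-2-enoyl chloride
Product: 9 5-[(2E)-1-hydroxybut-2-en-1-ylidene]-2,2-dimethyl-1,3-dioxane-4,6-dione
Conditions: pyridine (2 equiv), CH2Cl2, 0 °C to rt
Reagents that add atoms: none
Why: C-acylation of Meldrum's acid by the acid chloride gives the enolised acyl derivative, a storable precursor of crotonoylketene, with the E alkene unchanged.

**Step 6**
Reactants: 6 γ-hydroxy enal; 9 crotonoyl Meldrum's acid
Product: 11 (1S,5R)-3-formyl-6,6-dimethoxy-5-(prop-1-en-2-yl)cyclohex-2-en-1-yl (4E)-3-oxohex-4-enoate, via crotonoylketene 10 (not isolated)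
Conditions: toluene, 90 °C
Reagents that add atoms: none
Why: Thermal fragmentation of the acyl Meldrum's acid to the acylketene and its capture by the hindered secondary alcohol is a neutral β-keto ester synthesis that places the C1–C4/C15 unit (a Nazarov-type reagent) on O9 without touching the enal or the ketal.

**Step 7**
Reactants: 11 tethered keto ester enal
Product: 13 9α-hydroxy-8,8-dimethoxy-2,14-dioxo-10βH-eremophil-11-ene-1α-carboxylic acid 1,9-lactone, via lactone aldehyde enolate 12 (not isolated)
Conditions: Cs2CO3 (0.5 equiv), MeCN (0.01 M), 0 to 40 °C; aq. NH4Cl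
Reagents that add atoms: none
Why: Caesium carbonate deprotonates the β-keto ester at C1, which adds 5-exo-trig to C10 of the enal from the α face on which O9 holds it, giving the cis-fused γ-lactone and the aldehyde enolate 12; C5 of 12 then adds 6-endo-trig to C4 of the (E)-enone, and the product is drained as its stabilised 2-acyl-lactone enolate. The closest known reaction type is the base-mediated double Michael (anionic [4+2]) annulation of Nazarov reagents with activated cycloalkenes, together with the intramolecular double Michael reaction. C10 is fixed by the tether (a five-membered ring across C9–C10 can only be cis); C5 is fixed by stereoelectronically favoured axial attack of the exocyclic enolate on the chair of ring A, syn to the new C10–C1 bond (cis-decalin, CHO β); C4 is fixed by the E geometry of the enone in the resulting chair-like array, in which ring A lies away from the enone and the C4 methyl is pseudo-equatorial and so should end cis to the formyl group; C1 is epimerisable and should settle in the cis-fused lactone before it is erased in step 12. The step needs α-facial delivery and control of C4: the first is secured by the ester tether on the 9α-oxygen, the second by the chair of ring A with equatorial isopropenyl, since the alternative folding demands equatorial attack on a boat-like ring A.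

**Step 8**
Reactants: 13 tricyclic keto lactone aldehyde
Product: 15 9α-hydroxy-8,8-dimethoxy-2-oxo-10βH-eremophil-11-ene-1α-carboxylic acid 1,9-lactone, via tosylhydrazone 14 (not isolated)
Conditions: TsNHNH2 (1.05 equiv), MeOH, 0 °C; then catecholborane, CHCl3, 0 °C; NaOAc·3H2O, 60 °C
Reagents that add atoms: none
Why: Caglioti-type reduction: the sulfonylhydrazone should form at the aldehyde much faster than at the hindered ketone of the 2-acyl-lactone, and hydride addition to C=N followed by acetate-induced loss of sulfinate and dinitrogen turns CHO into the C14 methyl group on a quaternary carbon that cannot epimerise.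

**Step 9**
Reactants: 15 keto lactone ketal
Product: 16 9α-hydroxy-2,8-dioxo-10βH-eremophil-11-ene-1α-carboxylic acid 1,9-lactone
Conditions: TsOH·H2O (cat.), acetone/H2O (20:1), rt
Reagents that add atoms: water, O
Why: Acid-catalysed hydrolysis of the dimethyl ketal unmasks the C8 ketone under conditions mild enough that the isopropenyl group should stay out of conjugation and C7 should not epimerise.

**Step 10**
Reactants: 16 diketo lactone
Product: 17 8α,9α-dihydroxy-2-oxo-10βH-eremophil-11-ene-1α-carboxylic acid 1,9-lactone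
Conditions: NaHMDS (1.0 equiv), THF, −78 °C; then NaBH4, MeOH, −78 to −40 °C; AcOH
Reagents that add atoms: none
Why: With the 1,3-dicarbonyl unit masked as its sodium enolate, borohydride reduction is confined to the C8 ketone, and the small hydride should add axially from the β face, anti to the axial C9–O bond, to give the equatorial 8α-alcohol cis to O9 and trans to the isopropenyl group.

**Step 11**
Reactants: 17 hydroxy keto lactone; 18 (2R)-2-methylbutanoic acid
Product: 19 9α-hydroxy-8α-[(2R)-2-methylbutanoyloxy]-2-oxo-10βH-eremophil-11-ene-1α-carboxylic acid 1,9-lactone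
Conditions: DCC, DMAP (cat.), CH2Cl2, 0 °C to rt
Reagents that add atoms: none
Why: Steglich esterification of the only free hydroxyl group (O9 is still held in the lactone, so the regiochemistry is unambiguous) under conditions that should not enolise the α-stereocentre of the acid.

**Step 12**
Reactants: 19 ester keto lactone
Product: 21 9α-hydroxy-8α-[(2R)-2-methylbutanoyloxy]-10βH-eremophil-11-en-2-one, via keto acid 20 (not isolated)
Conditions: LiCl, DMSO/H2O (10:1), 120 °C
Reagents that add atoms: none
Why: Krapcho-type neutral hydrolysis of the activated 2-acyl-γ-lactone and decarboxylation of the β-keto acid remove the tether carbon, turning C1 into CH2 and freeing the 9α-hydroxyl group, while the ordinary secondary ester should survive.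

**Step 13**
Reactants: 21 9α-hydroxy ester; 22 tigloyl chloride
Product: 23 8α-[(2R)-2-methylbutanoyloxy]-9α-[(2E)-2-methylbut-2-enoyloxy]-10βH-eremophil-11-en-2-one, (4S,5R,7R,8R,9S,10S)
Conditions: pyridine, DMAP (cat.), CH2Cl2, 0 °C to rt
Reagents that add atoms: none
Why: DMAP-catalysed acylation of the remaining axial 9α-hydroxyl group by the acid chloride completes the diester, the E tiglate being the stable geometry that should not isomerise.

**Compound list**

1 | 4,4-dimethoxycyclohexa-2,5-dien-1-one | COC1(OC)C=CC(=O)C=C1 | starting material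
2 | 4,4,5,5-tetramethyl-2-(prop-1-en-2-yl)-1,3,2-dioxaborolane | CC(=C)B1OC(C)(C)C(C)(C)O1 | starting material
3 | (5R)-4,4-dimethoxy-5-(prop-1-en-2-yl)cyclohex-2-en-1-one | C=C(C)[C@H]1CC(=O)C=CC1(OC)OC | intermediate
4 | (1R,4R,6S)-5,5-dimethoxy-4-(prop-1-en-2-yl)-7-oxabicyclo[4.1.0]heptan-2-one | C=C(C)[C@H]1CC(=O)[C@@H]2O[C@@H]2C1(OC)OC | intermediate
5 | (1S,4R,6S)-5,5-dimethoxy-2-(methoxymethylidene)-4-(prop-1-en-2-yl)-7-oxabicyclo[4.1.0]heptane, E/Z mixture | C=C(C)[C@H]1CC(=COC)[C@@H]2O[C@@H]2C1(OC)OC | intermediate
6 | (3S,5R)-3-hydroxy-4,4-dimethoxy-5-(prop-1-en-2-yl)cyclohex-1-ene-1-carbaldehyde | C=C(C)[C@H]1CC(C=O)=C[C@H](O)C1(OC)OC | intermediate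
7 | 2,2-dimethyl-1,3-dioxane-4,6-dione (Meldrum's acid) | CC1(C)OC(=O)CC(=O)O1 | starting material
8 | (2E)-but-2-enoyl chloride | C/C=C/C(Cl)=O | starting material
9 | 5-[(2E)-1-hydroxybut-2-en-1-ylidene]-2,2-dimethyl-1,3-dioxane-4,6-dione | C/C=C/C(O)=C1C(=O)OC(C)(C)OC1=O | intermediate
10 | (4E)-hexa-1,4-diene-1,3-dione (crotonoylketene, not isolated) | C/C=C/C(=O)C=C=O | intermediate
11 | (1S,5R)-3-formyl-6,6-dimethoxy-5-(prop-1-en-2-yl)cyclohex-2-en-1-yl (4E)-3-oxohex-4-enoate | C=C(C)[C@H]1CC(C=O)=C[C@H](OC(=O)CC(=O)/C=C/C)C1(OC)OC | intermediate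
12 | caesium aldehyde enolate of the mono-Michael adduct: cis-fused γ-lactone on C9–C10, C1 bearing the (E)-but-2-enoyl group, C5=CH–O⁻ (not isolated; C1 and enolate geometry undefined) | [Cs+].C=C(C)[C@H]1CC(=C[O-])[C@H](C2C(=O)/C=C/C)[C@H](OC2=O)C1(OC)OC | intermediate
13 | 9α-hydroxy-8,8-dimethoxy-2,14-dioxo-10βH-eremophil-11-ene-1α-carboxylic acid 1,9-lactone (1βH, 4β-CH3, 5β-CHO, 7β-isopropenyl) | C=C(C)[C@H]1C[C@@]2(C=O)[C@H]([C@@H]3C(=O)C[C@@H]2C)[C@H](OC3=O)C1(OC)OC | intermediate
14 | 14-(4-methylbenzenesulfonyl)hydrazone of 13 (not isolated) | C=C(C)[C@H]1C[C@@]2(C=NNS(=O)(=O)c4ccc(C)cc4)[C@H]([C@@H]3C(=O)C[C@@H]2C)[C@H](OC3=O)C1(OC)OC | intermediate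
15 | 9α-hydroxy-8,8-dimethoxy-2-oxo-10βH-eremophil-11-ene-1α-carboxylic acid 1,9-lactone | C=C(C)[C@H]1C[C@@]2(C)[C@H]([C@@H]3C(=O)C[C@@H]2C)[C@H](OC3=O)C1(OC)OC | intermediate
16 | 9α-hydroxy-2,8-dioxo-10βH-eremophil-11-ene-1α-carboxylic acid 1,9-lactone | C=C(C)[C@H]1C[C@@]2(C)[C@H]([C@@H]3C(=O)C[C@@H]2C)[C@H](OC3=O)C1=O | intermediate
17 | 8α,9α-dihydroxy-2-oxo-10βH-eremophil-11-ene-1α-carboxylic acid 1,9-lactone | C=C(C)[C@H]1C[C@@]2(C)[C@H]([C@@H]3C(=O)C[C@@H]2C)[C@H](OC3=O)[C@@H]1O | intermediate
18 | (2R)-2-methylbutanoic acid | CC[C@@H](C)C(=O)O | starting material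
19 | 9α-hydroxy-8α-[(2R)-2-methylbutanoyloxy]-2-oxo-10βH-eremophil-11-ene-1α-carboxylic acid 1,9-lactone | C=C(C)[C@H]1C[C@@]2(C)[C@H]([C@@H]3C(=O)C[C@@H]2C)[C@H](OC3=O)[C@@H]1OC(=O)[C@H](C)CC | intermediate
20 | 9α-hydroxy-8α-[(2R)-2-methylbutanoyloxy]-2-oxo-10βH-eremophil-11-ene-1α-carboxylic acid (not isolated) | C=C(C)[C@H]1C[C@@]2(C)[C@H]([C@@H](C(=O)O)C(=O)C[C@@H]2C)[C@H](O)[C@@H]1OC(=O)[C@H](C)CC | intermediate
21 | 9α-hydroxy-8α-[(2R)-2-methylbutanoyloxy]-10βH-eremophil-11-en-2-one | C=C(C)[C@H]1C[C@@]2(C)[C@H](CC(=O)C[C@@H]2C)[C@H](O)[C@@H]1OC(=O)[C@H](C)CC | intermediate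
22 | (2E)-2-methylbut-2-enoyl chloride (tigloyl chloride) | C/C=C(\C)C(Cl)=O | starting material
23 | (4S,5R,7R,8R,9S,10S)-8-[(2R)-2-methylbutanoyloxy]-9-[(2E)-2-methylbut-2-enoyloxy]eremophil-11-en-2-one (4β,5β-dimethyl, 7β-isopropenyl, 8α,9α-diacyloxy, 10βH) | C=C(C)[C@H]1C[C@@]2(C)[C@H](CC(=O)C[C@@H]2C)[C@H](OC(=O)/C(C)=C/C)[C@@H]1OC(=O)[C@H](C)CC | target

**Step count and risks**

Total step count: 13. Longest linear sequence: 12 steps (steps 1–4 and 6–13); step 5 prepares the acylating agent.

The three steps most likely to fail: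

- **Step 7.** Proton transfer from the very acidic C1–H of the first Michael adduct may quench the aldehyde enolate, so that the sequence stalls after the first addition. The chain may also fold with ring A under the enone and erode the C4 configuration. Fallback, from 11 back to 13: DBU (1.0 equiv) in CH2Cl2 at −20 °C with an acetic acid quench should stop after the first addition and give the mono-Michael lactone aldehyde F1 (mixture at C1 and C5). Pyrrolidine and acetic acid (20 mol % each) in CHCl3 at 40 °C would then form the C5 enamine, whose 6-endo Michael addition to the enone through the same chair-like array, followed by hydrolysis on work-up, returns to 13.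

- **Step 8.** Hydrazone formation and reduction may fail to discriminate between the aldehyde and the ketone of the 2-acyl-lactone, leading to over-reduction or cyclocondensation at the 1,3-dicarbonyl unit. Fallback, from 13 back to 15: NaBH4 (0.3 equiv) in EtOH at −78 °C should reduce only the aldehyde to the primary alcohol F2. 1,1'-Thiocarbonyldiimidazole with DMAP in CH2Cl2 converts it into the imidazolylthiocarbonate F3, and Bu3SnH/AIBN in toluene at 110 °C (Barton–McCombie deoxygenation) gives 15.

- **Step 13** (together with the unmasking in step 12). 1,2-Acyl migration between the cis-vicinal O8 and O9 may scramble the ester positions once 9-OH is free, and acylation of the hindered axial 9-OH may be sluggish. Fallback, from 17 back to 23: the 8-hydroxyl group is protected with TESOTf/2,6-lutidine as the silyl ether F4. LiCl in DMSO/H2O at 120 °C gives the decarboxylated 9α-alcohol F5, and tigloyl chloride/pyridine/DMAP gives the tiglate F6. HF·pyridine in THF frees the 8α-alcohol F7, which is esterified with 18 (DCC, DMAP cat.) to give 23.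

**Further compounds**

F1 | step 7 | mono-Michael lactone aldehyde: 13 without the C4–C5 bond (5-CHO with C5–H, C1 bearing the (E)-but-2-enoyl group; mixture at C1 and C5) | C=C(C)[C@H]1CC(C=O)[C@H](C2C(=O)/C=C/C)[C@H](OC2=O)C1(OC)OC
F2 | step 8 | 14-hydroxy analogue of 15 (5β-CH2OH): 9α,14-dihydroxy-8,8-dimethoxy-2-oxo-10βH-eremophil-11-ene-1α-carboxylic acid 1,9-lactone | C=C(C)[C@H]1C[C@@]2(CO)[C@H]([C@@H]3C(=O)C[C@@H]2C)[C@H](OC3=O)C1(OC)OC
F3 | step 8 | 14-O-(1H-imidazol-1-ylcarbonothioyl) derivative of F2 | C=C(C)[C@H]1C[C@@]2(COC(=S)n4ccnc4)[C@H]([C@@H]3C(=O)C[C@@H]2C)[C@H](OC3=O)C1(OC)OC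
F4 | step 13 | 8-O-triethylsilyl ether of 17 | C=C(C)[C@H]1C[C@@]2(C)[C@H]([C@@H]3C(=O)C[C@@H]2C)[C@H](OC3=O)[C@@H]1O[Si](CC)(CC)CC
F5 | step 13 | 9α-hydroxy-8α-(triethylsilyloxy)-10βH-eremophil-11-en-2-one | C=C(C)[C@H]1C[C@@]2(C)[C@H](CC(=O)C[C@@H]2C)[C@H](O)[C@@H]1O[Si](CC)(CC)CC
F6 | step 13 | 9α-[(2E)-2-methylbut-2-enoyloxy]-8α-(triethylsilyloxy)-10βH-eremophil-11-en-2-one | C=C(C)[C@H]1C[C@@]2(C)[C@H](CC(=O)C[C@@H]2C)[C@H](OC(=O)/C(C)=C/C)[C@@H]1O[Si](CC)(CC)CC
F7 | step 13 | 8α-hydroxy-9α-[(2E)-2-methylbut-2-enoyloxy]-10βH-eremophil-11-en-2-one | C=C(C)[C@H]1C[C@@]2(C)[C@H](CC(=O)C[C@@H]2C)[C@H](OC(=O)/C(C)=C/C)[C@@H]1O
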